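**Retrosynthetic overview**
- The target is cut at C13=C14 (Horner–Wadsworth–Emmons) back to a 2,3-diacetoxy 14,15-dinor-labd-7-en-13-one carrying its C13 ketone as a dioxolane.
- Key step: the C9–H bond, the C9 stereocentre and the 7,8-olefin are formed together by the sigmatropic allylic diazene rearrangement (Myers reductive transposition) of a 7-hydroxy-8-ene. That alcohol comes from a 9-ketone by Grignard addition of the side chain, [3,3] chromate transposition and Luche reduction.
- The cis-2,3-diol comes from substrate-controlled OsO4 dihydroxylation of a ring A 2,3-olefin on the face opposite the 10-methyl.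
- Ring A (with the C4 gem-dimethyl group and the 2,3-olefin) is closed by a 6-exo reductive Heck cyclisation of a (Z)-vinyl iodide onto the isopropenyl group. C10 is set beforehand by double alkylation anti to isopropenyl.
- Ring B is bought as (S)-(+)-carvone, the only source of chirality. Ring order: B (purchased), then A.

Assumption: labdane numbering (C1–C20) is used for positions, ent-α/β descriptors follow the usual ent convention, and in the real compounds the 10-methyl is α, H-5 and H-9 are β and the C2/C3 oxygens are β.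

**Step 1**
Reactants: 1 ethyl (2Z)-3-iodoprop-2-enoate
Product: 2 (2Z)-3-iodoprop-2-en-1-ol
Conditions: i-Bu2AlH (2.2 equiv), CH2Cl2, −78 → 0 °C; aq. KNaC4H4O6 work-up
Reagents that add atoms: none
Why: Hydride reduction of the ester to the allylic alcohol at low temperature leaves the vinyl iodide and its Z geometry intact.

**Step 2**
Reactants: 2 (2Z)-3-iodoprop-2-en-1-ol
Product: 3 (1Z)-3-bromo-1-iodoprop-1-ene
Conditions: CBr4 (1.1 equiv), PPh3 (1.1 equiv), CH2Cl2, 0 °C
Reagents that add atoms: tetrabromomethane BrC(Br)(Br)Br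
Why: Appel bromination activates the allylic alcohol under neutral conditions without isomerising the (Z)-vinyl iodide.

**Step 3**
Reactants: 4 (S)-(+)-carvone
Product: 6 (5S)-2,6-dimethyl-5-(prop-1-en-2-yl)cyclohex-2-en-1-one (6-methylcarvone; C6 epimers), via lithium dienolate 5 (not isolated)
Conditions: LiN(i-Pr)2 (1.05 equiv, commercial solution), THF, −78 °C; MeI, −78 → 0 °C
Reagents that add atoms: iodomethane CI
Why: Kinetic α′-deprotonation gives the cross-conjugated dienolate, which is C-methylated (enolate alkylation); the new C6 centre is re-enolised in step 4 and the purchased C5 centre is untouched.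

**Step 4**
Reactants: 6 6-methylcarvone; 3 (1Z)-3-bromo-1-iodoprop-1-ene
Product: 8 (5R,6R)-6-[(2Z)-3-iodoprop-2-en-1-yl]-2,6-dimethyl-5-(prop-1-en-2-yl)cyclohex-2-en-1-one, via lithium dienolate 7 (not isolated)
Conditions: LiN(i-Pr)2 (1.1 equiv), THF, −78 °C; DMPU (2 equiv); 3 (1.2 equiv), −78 → −20 °C
Reagents that add atoms: none
Why: Enolate alkylation (SN2 on the allylic bromide) occurs on the face anti to the adjacent isopropenyl group, so the iodoallyl chain (future C1–C3) ends up trans to isopropenyl and the methyl cis, which fixes quaternary C10 relative to C5.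

**Step 5**
Reactants: 8 iodoallyl ketone
Product: 9 (4aR,8aR)-2,5,5,8a-tetramethyl-4a,5,8,8a-tetrahydronaphthalen-1(4H)-one
Conditions: Pd(OAc)2 (10 mol %), PPh3 (20 mol %), HCO2Na (2 equiv), Et4NCl (1 equiv), DMF, 80 °C
Reagents that add atoms: none
Why: Reductive Heck cyclisation closes ring A: zerovalent palladium formed in situ adds to the (Z)-vinyl iodide, 6-exo-trig carbopalladation of the isopropenyl group follows, and formate reduces the neopentyl Pd–C bond (no β-hydrogen), creating the C4 gem-dimethyl carbon and the 2,3-olefin with the trans fusion already dictated by C5/C10.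

**Step 6**
Reactants: 9 bicyclic dienone; 10 2-(2-bromoethyl)-2-methyl-1,3-dioxolane
Product: 12 13,13-(ethylenedioxy)-14,15-dinor-ent-labda-2,7-dien-9-ol (9-OH syn to the 10-methyl), via Grignard reagent 11 (not isolated)
Conditions: 10 (2 equiv), Mg turnings, THF, 25–35 °C; then 9, LaCl3·2LiCl (30 mol %), THF, 0 °C → rt; H2O work-up
Reagents that add atoms: none
Why: Lewis-acid-assisted Grignard 1,2-addition to the hindered, non-enolisable enone carbonyl installs C11–C13 and C16 as a masked methyl ketone; the carbinol configuration (attack anti to the axial 10-methyl) is irrelevant because C9 becomes sp2 in step 7.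

**Step 7**
Reactants: 12 tertiary allylic alcohol
Product: 13 13,13-(ethylenedioxy)-14,15-dinor-ent-labda-2,8-dien-7-one
Conditions: pyridinium chlorochromate (C5H5NH)[CrO3Cl] (3 equiv), NaOAc, 4 Å molecular sieves, CH2Cl2, rt
Reagents that add atoms: pyridinium chlorochromate [O-][Cr](=O)(=O)Cl.c1cc[nH+]cc1
Why: Dauben oxidative transposition, in which the tertiary allylic chromate ester undergoes a [3,3]-sigmatropic shift to C7 and is oxidised there, gives the tetrasubstituted 8-en-7-one.

**Step 8**
Reactants: 13 dienone ketal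
Product: 14 ent-2α,3α-dihydroxy-13,13-(ethylenedioxy)-14,15-dinorlabd-8-en-7-one
Conditions: OsO4 (2 mol %), N-methylmorpholine N-oxide (1.5 equiv), acetone/H2O (4:1), rt
Reagents that add atoms: N-methylmorpholine N-oxide C[N+]1([O-])CCOCC1; water O
Why: Upjohn cis-dihydroxylation is chemoselective for the cis-disubstituted ring A olefin over the electron-poor tetrasubstituted enone, and OsO4 approaches the face opposite the syn-axial 10-methyl and 4-methyl groups, setting C2 and C3 together (cis diol trans to the 10-methyl).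

**Step 9**
Reactants: 14 diol
Product: 15 ent-2α,3α-diacetoxy-13,13-(ethylenedioxy)-14,15-dinorlabd-8-en-7-one
Conditions: Ac2O (5 equiv), pyridine, DMAP (10 mol %), rt
Reagents that add atoms: acetic anhydride CC(=O)OC(C)=O
Why: DMAP-catalysed acylation esterifies both secondary hydroxyls, including the hindered axial C3–OH, and these are the acetates kept in the target.

**Step 10**
Reactants: 15 diacetoxy enone
Product: 16 ent-2α,3α-diacetoxy-13,13-(ethylenedioxy)-7β-hydroxy-14,15-dinorlabd-8-ene (7-OH syn to the 10-methyl)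
Conditions: NaBH4 (1.5 equiv), CeCl3·7H2O (1.2 equiv), MeOH, −78 → −20 °C
Reagents that add atoms: none
Why: Luche 1,2-reduction delivers hydride axially to C7 from the face opposite the 10-methyl, giving the pseudo-equatorial allylic alcohol (OH syn to the 10-methyl) without touching acetates, ketal or the tetrasubstituted olefin.

**Step 11**
Reactants: 16 allylic alcohol
Product: 19 ent-2α,3α-diacetoxy-13,13-(ethylenedioxy)-14,15-dinorlabd-7-ene, via N-sulfonylhydrazine adduct 17 (not isolated), via allylic diazene 18 (not isolated)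
Conditions: 2-nitrobenzenesulfonylhydrazide (2 equiv), PPh3 (2 equiv), diethyl azodicarboxylate (2 equiv), THF, −30 °C, 2 h; then 23 °C, 3 h
Reagents that add atoms: none
Why: Myers reductive 1,3-transposition: Mitsunobu displacement by the sulfonylhydrazide inverts C7, sulfinate loss gives the monoalkyl diazene, and its concerted sigmatropic (retro-ene) loss of N2 transfers hydrogen suprafacially to C9 on the face anti to the 10-methyl, forming the C9–H bond, the C9 stereocentre (side chain equatorial, syn to the 10-methyl) and the 7,8-olefin in one event.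

**Step 12**
Reactants: 19 ketal
Product: 20 ent-2α,3α-diacetoxy-14,15-dinorlabd-7-en-13-one
Conditions: AcOH/THF/H2O (3:1:1), 40 °C
Reagents that add atoms: water O
Why: Mild acid-catalysed acetal hydrolysis frees the methyl ketone while the acetates, the trisubstituted olefin and all stereocentres are left alone.

**Step 13**
Reactants: 20 methyl ketone; 21 trimethylsilyl (diethoxyphosphoryl)acetate
Product: 23 ent-2α,3α-diacetoxylabda-7,13E-dien-15-oic acid (target), via trimethylsilyl ester 22 (not isolated)
Conditions: 21 (1.5 equiv), NaH (1.5 equiv), THF, 0 °C; then 20, 0 → 60 °C; 1 M HCl work-up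
Reagents that add atoms: none
Why: Horner–Wadsworth–Emmons olefination of the methyl ketone gives mainly the E trisubstituted enoate (about 4:1, the Z isomer removed by chromatography), and the silyl ester is cleaved on acidic work-up, so the free acid is obtained without a saponification that would cleave the acetates.

**Compound list**
1 | ethyl (2Z)-3-iodoprop-2-enoate | CCOC(=O)/C=C\I | starting material
2 | (2Z)-3-iodoprop-2-en-1-ol | OC/C=C\I | intermediate
3 | (1Z)-3-bromo-1-iodoprop-1-ene | BrC/C=C\I | intermediate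
4 | (S)-(+)-carvone, (5S)-2-methyl-5-(prop-1-en-2-yl)cyclohex-2-en-1-one | O=C1C(C)=CC[C@H](C(C)=C)C1 | starting material
5 | lithium cross-conjugated dienolate of 4 (O–C1=C6) | [Li+].[O-]C1=C[C@@H](C(C)=C)CC=C1C | intermediate
6 | (5S)-2,6-dimethyl-5-(prop-1-en-2-yl)cyclohex-2-en-1-one (6-methylcarvone, C6 epimers) | O=C1C(C)=CC[C@H](C(C)=C)C1C | intermediate
7 | lithium cross-conjugated dienolate of 6 (O–C1=C6) | [Li+].[O-]C1=C(C)[C@@H](C(C)=C)CC=C1C | intermediate
8 | (5R,6R)-6-[(2Z)-3-iodoprop-2-en-1-yl]-2,6-dimethyl-5-(prop-1-en-2-yl)cyclohex-2-en-1-one | I/C=C\C[C@@]1(C)C(=O)C(C)=CC[C@@H]1C(C)=C | intermediate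
9 | (4aR,8aR)-2,5,5,8a-tetramethyl-4a,5,8,8a-tetrahydronaphthalen-1(4H)-one (trans-fused) | C1=CC[C@@]2(C)C(=O)C(C)=CC[C@@H]2C1(C)C | intermediate
10 | 2-(2-bromoethyl)-2-methyl-1,3-dioxolane | CC1(CCBr)OCCO1 | starting material
11 | [2-(2-methyl-1,3-dioxolan-2-yl)ethyl]magnesium bromide | CC1(CC[Mg]Br)OCCO1 | intermediate
12 | 13,13-(ethylenedioxy)-14,15-dinor-ent-labda-2,7-dien-9-ol (9-OH syn to the 10-methyl) | C1=CC[C@@]2(C)[C@@](O)(CCC3(C)OCCO3)C(C)=CC[C@@H]2C1(C)C | intermediate
13 | 13,13-(ethylenedioxy)-14,15-dinor-ent-labda-2,8-dien-7-one | C1=CC[C@@]2(C)C(CCC3(C)OCCO3)=C(C)C(=O)C[C@@H]2C1(C)C | intermediate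
14 | ent-2α,3α-dihydroxy-13,13-(ethylenedioxy)-14,15-dinorlabd-8-en-7-one | O[C@H]1C[C@@]2(C)C(CCC3(C)OCCO3)=C(C)C(=O)C[C@@H]2C(C)(C)[C@H]1O | intermediate
15 | ent-2α,3α-diacetoxy-13,13-(ethylenedioxy)-14,15-dinorlabd-8-en-7-one | CC(=O)O[C@H]1C[C@@]2(C)C(CCC3(C)OCCO3)=C(C)C(=O)C[C@@H]2C(C)(C)[C@H]1OC(C)=O | intermediate
16 | ent-2α,3α-diacetoxy-13,13-(ethylenedioxy)-7β-hydroxy-14,15-dinorlabd-8-ene (7-OH syn to the 10-methyl) | CC(=O)O[C@H]1C[C@@]2(C)C(CCC3(C)OCCO3)=C(C)[C@H](O)C[C@@H]2C(C)(C)[C@H]1OC(C)=O | intermediate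
17 | C7 N-(2-nitrophenylsulfonyl)hydrazine adduct of 16 (C7–N anti to the 10-methyl) | CC(=O)O[C@H]1C[C@@]2(C)C(CCC3(C)OCCO3)=C(C)[C@@H](N(N)S(=O)(=O)c3ccccc3[N+](=O)[O-])C[C@@H]2C(C)(C)[C@H]1OC(C)=O | intermediate
18 | C7 monoalkyl diazene (C7–N=NH anti to the 10-methyl) | CC(=O)O[C@H]1C[C@@]2(C)C(CCC3(C)OCCO3)=C(C)[C@@H](N=N)C[C@@H]2C(C)(C)[C@H]1OC(C)=O | intermediate
19 | ent-2α,3α-diacetoxy-13,13-(ethylenedioxy)-14,15-dinorlabd-7-ene | CC(=O)O[C@H]1C[C@@]2(C)[C@H](CCC3(C)OCCO3)C(C)=CC[C@@H]2C(C)(C)[C@H]1OC(C)=O | intermediate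
20 | ent-2α,3α-diacetoxy-14,15-dinorlabd-7-en-13-one | CC(=O)O[C@H]1C[C@@]2(C)[C@H](CCC(C)=O)C(C)=CC[C@@H]2C(C)(C)[C@H]1OC(C)=O | intermediate
21 | trimethylsilyl (diethoxyphosphoryl)acetate | CCOP(=O)(CC(=O)O[Si](C)(C)C)OCC | starting material
22 | trimethylsilyl ent-2α,3α-diacetoxylabda-7,13E-dien-15-oate | CC(=O)O[C@H]1C[C@@]2(C)[C@H](CC/C(C)=C/C(=O)O[Si](C)(C)C)C(C)=CC[C@@H]2C(C)(C)[C@H]1OC(C)=O | intermediate
23 | ent-2α,3α-diacetoxylabda-7,13E-dien-15-oic acid, (2E)-5-[(1R,4aS,6R,7S,8aS)-6,7-diacetoxy-2,5,5,8a-tetramethyl-1,4,4a,5,6,7,8,8a-octahydronaphthalen-1-yl]-3-methylpent-2-enoic acid | CC(=O)O[C@H]1C[C@@]2(C)[C@H](CC/C(C)=C/C(=O)O)C(C)=CC[C@@H]2C(C)(C)[C@H]1OC(C)=O | target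

**Step count**
Total: 13 steps. Longest linear sequence: 12 steps (steps 1, 2 and 4–13, from ethyl (2Z)-3-iodoprop-2-enoate through bromide 3 to the target). The chain from (S)-carvone (steps 3–13) is 11 steps and meets the longer chain at step 4.

**Steps most likely to fail**

Step 5 (reductive Heck closure of ring A). Premature formate reduction of the vinyl–Pd species, or further reaction of the neopentyl–Pd intermediate, may compete with the 6-exo closure. The fallback sets out from 6 and returns at 9. The lithium enolate of 6 is alkylated with commercial 3-bromo-1-(trimethylsilyl)prop-1-yne to give the silylalkyne F1. F1 is semihydrogenated (H2, Pd/CaCO3 poisoned with Pb(OAc)2, quinoline) to the (Z)-vinylsilane F2. F2 is then treated with CF3CO2H in CH2Cl2 at 0 °C: Markovnikov protonation of the isopropenyl group gives the tertiary C4 cation, which is captured at the silicon-bearing carbon (vinylsilane-terminated cation–olefin cyclisation, ipso substitution with retention) to deliver the 2,3-olefin and the gem-dimethyl carbon of 9 without any palladium chemistry.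

Step 7 (oxidative transposition). The very hindered tertiary alcohol may dehydrate, or the acidic chromium reagent may open the dioxolane. The fallback sets out from 12 and returns at 13. The oxidation is separated from the rearrangement: Ph3SiOReO3 (5 mol %) in Et2O at 0 °C effects the redox-neutral [3,3] allylic transposition to the secondary allylic alcohol F3, which is favoured because the olefin becomes tetrasubstituted. MnO2 in CH2Cl2 then oxidises F3 to 13.

Step 11 (Mitsunobu/diazene sequence). Displacement at the hindered secondary allylic carbinol next to a tetrasubstituted olefin may be slow or give elimination. The fallback sets out from 16 and returns at 19. The alcohol is converted with ClCO2Me, pyridine and DMAP into the allylic methyl carbonate F4. F4 is reduced with HCO2NH4, Pd(OAc)2 (5 mol %) and n-Bu3P in dioxane at 80 °C (Tsuji–Mandai formate reduction): zerovalent palladium ionises anti to the carbonate and hydride is passed from palladium to the more substituted allyl terminus C9. This gives the same net anti 1,3-transposition, hence the same C9 configuration and 7,8-olefin as 19.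

**Further compounds**
F1 | step 5 | (5R,6R)-2,6-dimethyl-5-(prop-1-en-2-yl)-6-[3-(trimethylsilyl)prop-2-yn-1-yl]cyclohex-2-en-1-one | C[Si](C)(C)C#CC[C@@]1(C)C(=O)C(C)=CC[C@@H]1C(C)=C
F2 | step 5 | (5R,6R)-2,6-dimethyl-5-(prop-1-en-2-yl)-6-[(2Z)-3-(trimethylsilyl)prop-2-en-1-yl]cyclohex-2-en-1-one | C[Si](C)(C)/C=C\C[C@@]1(C)C(=O)C(C)=CC[C@@H]1C(C)=C
F3 | step 7 | 13,13-(ethylenedioxy)-14,15-dinor-ent-labda-2,8-dien-7-ol (7-OH syn to the 10-methyl) | C1=CC[C@@]2(C)C(CCC3(C)OCCO3)=C(C)[C@H](O)C[C@@H]2C1(C)C
F4 | step 11 | methyl carbonate of 16 (C7–OCO2Me syn to the 10-methyl) | CC(=O)O[C@H]1C[C@@]2(C)C(CCC3(C)OCCO3)=C(C)[C@H](OC(=O)OC)C[C@@H]2C(C)(C)[C@H]1OC(C)=O
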